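The pyranone ring C is cut at O1–C8a and C4–C4a, which reveals a 4-aryl-β-lactone and an aryl iodide. The key step exploits the ortho pairing on ring A of the ether oxygen O1 (on C8a, flanked by the C8 methoxy) and the C4 ketone (on C4a). In a palladium/norbornene (Catellani-type) annulation, 1-iodo-2,3-dimethoxybenzene takes up the acyl–O bond of the enantiopure lactone: ortho C–H acylation and ipso C–O coupling close the chromanone in one operation, with the stereocenter untouched. The lactone comes in one step from the benzyl-protected aldehyde by an asymmetric ketene–aldehyde [2+2] cycloaddition; hydrogenolysis ends the route.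

Key step: step 3

Remark: the target is the 2S flavanone. The quinidine-derived catalyst of step 2 is assumed to give the S lactone, by analogy with the known sense of cinchona-alkaloid-catalysed ketene–aldehyde cycloadditions; if the sense proves opposite, the quinine-derived pseudoenantiomer takes its place.

Step 1
Reactants: 1 3-hydroxy-4,5-dimethoxybenzaldehyde
Product: 2 3-(benzyloxy)-4,5-dimethoxybenzaldehyde
Conditions: BnBr, K2CO3, DMF, rt
Reagents that add atoms: benzyl bromide, BrCc1ccccc1
Why: Williamson ether synthesis: the phenoxide of 1, the only acidic site, is alkylated by benzyl bromide, which masks the phenol that would otherwise be acylated in step 2 and would compete for the lactone and for palladium in step 3; no stereocenter is involved.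

Step 2
Reactants: 2 3-(benzyloxy)-4,5-dimethoxybenzaldehyde
Product: 4 (S)-4-[3-(benzyloxy)-4,5-dimethoxyphenyl]oxetan-2-one, via ketene 3 (not isolated)
Conditions: AcCl (slow addition), i-Pr2NEt, O-trimethylsilylquinidine (10 mol%), LiClO4, CH2Cl2/Et2O, −78 °C
Reagents that add atoms: acetyl chloride, CC(Cl)=O
Why: Alkaloid-catalysed asymmetric acyl halide–aldehyde cyclocondensation (nucleophile-catalysed ketene–aldehyde [2+2] cycloaddition): the catalyst amine adds to ketene 3 to give a chiral ammonium enolate that attacks one face of the LiClO4-activated aldehyde in a closed transition state and then lactonises with release of the catalyst, so the catalyst sets the C4 stereocenter (S expected from the quinidine-derived pseudoenantiomer), while the two meta oxygens should keep the aldehyde about as electrophilic as benzaldehyde.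

Step 3
Reactants: 4 (S)-4-[3-(benzyloxy)-4,5-dimethoxyphenyl]oxetan-2-one, 5 1-iodo-2,3-dimethoxybenzene
Product: 6 (S)-2-[3-(benzyloxy)-4,5-dimethoxyphenyl]-7,8-dimethoxychroman-4-one
Conditions: Pd(OAc)2 (10 mol%), RuPhos (20 mol%), norbornene (1 equiv), K2CO3 (2 equiv), 4 (1.5 equiv), toluene, 70 °C
Reagents that add atoms: none
Why: Proposed new method: in this Catellani-type palladium/norbornene annulation, zerovalent palladium adds to the C–I bond of 5, norbornene inserts and the only free ortho C–H is palladated to an aryl–norbornyl palladacycle of divalent palladium, which cleaves the strained acyl–O bond of lactone 4 to a tetravalent-palladium acyl alkoxide; aryl–acyl reductive elimination then forms C4–C4a, norbornene is expelled by β-carbon elimination because both ortho positions are now filled, and the tethered alkoxide on divalent palladium forms O1–C8a by C–O reductive elimination, returning zerovalent palladium (all intermediates stay bound to palladium, none is set free). The closest known reactions, all under palladium/norbornene catalysis, are the ortho-acylation of aryl iodides by anhydrides, the formal insertion of the arene C–H/C–I pair into the C(O)–S bond of thioesters and the annulation of aryl iodides with epoxides that ends in ipso C(aryl)–O reductive elimination; what is new is a β-lactone as the donor of both the acyl group and the alkoxide. Ring C is closed as a formal [4+2] ring expansion of the lactone, its last bond made by reductive elimination from a seven-membered aryl–palladium–alkoxide chelate. No stereocenter is formed: C2 of 6 is C4 of 4, whose C–O bond is never broken, so the S configuration should be carried over with retention. Regiochemistry is fixed by the iodine atom, which puts O1 on the carbon next to the C8 methoxy (the methoxy also being the ortho blocking group that limits the reaction to one C–H acylation and forces norbornene extrusion) and the ketone on the neighbouring carbon, the orientation that nucleophilic addition of the oxygen to the corresponding 3-methoxyaryne would not give. The step needs acyl–O instead of benzylic C–O cleavage of 4 (the hindered secondary benzylic carbon resists attack by the bulky palladacycle), C–O reductive elimination instead of β-hydride elimination of the secondary alkoxide (chelation and the bulky biarylphosphine RuPhos) and no retro-oxa-Michael opening of 6 (weak, insoluble K2CO3 in toluene at 70 °C, a temperature chosen to stay below thermal decarboxylation of 4).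

Step 4
Reactants: 6 (S)-2-[3-(benzyloxy)-4,5-dimethoxyphenyl]-7,8-dimethoxychroman-4-one
Product: 7 (S)-2-(3-hydroxy-4,5-dimethoxyphenyl)-7,8-dimethoxychroman-4-one
Conditions: H2 (1 atm), Pd/C, EtOAc, rt
Reagents that add atoms: none
Why: Heterogeneous catalytic hydrogenolysis of the benzyl aryl ether under neutral conditions, which should cleave the O–CH2Ph bond much faster than it touches the aryl ketone or the cyclic benzylic C2–O1 bond and uses no base, so the C2 stereocenter is kept.

Compound list
1 | 3-hydroxy-4,5-dimethoxybenzaldehyde | COc1cc(C=O)cc(O)c1OC | starting material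
2 | 3-(benzyloxy)-4,5-dimethoxybenzaldehyde | COc1cc(C=O)cc(OCc2ccccc2)c1OC | intermediate
3 | ketene (formed in the flask from acetyl chloride and i-Pr2NEt) | C=C=O | intermediate
4 | (S)-4-[3-(benzyloxy)-4,5-dimethoxyphenyl]oxetan-2-one | O=C1C[C@@H](c2cc(OC)c(OC)c(OCc3ccccc3)c2)O1 | intermediate
5 | 1-iodo-2,3-dimethoxybenzene | COc1cccc(I)c1OC | starting material
6 | (S)-2-[3-(benzyloxy)-4,5-dimethoxyphenyl]-7,8-dimethoxychroman-4-one | COc1cc([C@@H]2CC(=O)c3ccc(OC)c(OC)c3O2)cc(OCc2ccccc2)c1OC | intermediate
7 | (S)-2-(3-hydroxy-4,5-dimethoxyphenyl)-7,8-dimethoxychroman-4-one | COc1cc([C@@H]2CC(=O)c3ccc(OC)c(OC)c3O2)cc(O)c1OC | target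

Total step count: 4. Longest linear sequence: 4 steps (1 → 2 → 4 → 6 → 7); 5 enters at step 3.

Steps most likely to fail

1. Step 3. Acyl–O activation of the lactone by the palladacycle may be too slow to compete with thermal decarboxylation of the lactone. The palladium alkoxide may undergo β-hydride elimination in place of C–O reductive elimination. The base may erode the enantiomeric purity through retro-oxa-Michael opening and reclosure of the product. The fallback uses known chemistry, sets out from 2 and comes back at 6. Commercial 1-(2-hydroxy-3,4-dimethoxyphenyl)ethanone is silylated on both the phenol and the enol oxygen (TBSOTf, Et3N, CH2Cl2, 0 °C) to give tert-butyl{[1-(2-{[tert-butyl(dimethyl)silyl]oxy}-3,4-dimethoxyphenyl)ethenyl]oxy}dimethylsilane F1. A catalytic asymmetric Mukaiyama aldol addition of this enol silane to 2 (SiCl4, chiral bisphosphoramide catalyst, CH2Cl2, −78 °C, the catalyst antipode chosen to give the R carbinol) should give (R)-3-[3-(benzyloxy)-4,5-dimethoxyphenyl]-1-(2-{[tert-butyl(dimethyl)silyl]oxy}-3,4-dimethoxyphenyl)-3-hydroxypropan-1-one F2. Buffered fluoride (TBAF, AcOH, THF, 0 °C) then frees the phenol to give (R)-3-[3-(benzyloxy)-4,5-dimethoxyphenyl]-3-hydroxy-1-(2-hydroxy-3,4-dimethoxyphenyl)propan-1-one F3. An intramolecular Mitsunobu etherification (PPh3, DIAD, THF, 0 °C) closes ring C with inversion at the carbinol carbon and should give 6 with the S configuration.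

2. Step 2. The aromatic aldehyde may react too slowly with the ammonium enolate, so that ketene dimerisation outruns the cross reaction. Facial selectivity may be insufficient. The benzylic lactone may open or lose CO2 during isolation. The fallback sets out from 2 and comes back at 4. A catalytic asymmetric Mukaiyama acetate aldol addition of 1-(tert-butyldimethylsilyloxy)-1-methoxyethene to 2 (SiCl4, chiral bisphosphoramide catalyst, CH2Cl2, −78 °C) should give methyl (S)-3-[3-(benzyloxy)-4,5-dimethoxyphenyl]-3-hydroxypropanoate F4. Saponification (LiOH, THF/H2O, 0 °C, then mild acid) gives (S)-3-[3-(benzyloxy)-4,5-dimethoxyphenyl]-3-hydroxypropanoic acid F5. Lactonisation by carboxyl activation (PhSO2Cl, pyridine, 0 °C) does not touch the carbinol C–O bond and should therefore give 4 with retention.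

3. Step 4. Over-reduction may occur alongside O-debenzylation: hydrogenolysis of the benzylic C2–O1 bond (ring opening to the dihydrochalcone) or reduction of the aryl ketone. The fallback sets out from 6 and comes back at 7. It replaces hydrogenolysis by Lewis-acid debenzylation with a cation scavenger (BCl3, pentamethylbenzene, CH2Cl2, −78 °C). This transfers the benzyl cation to the scavenger, leaves the ketone and the ring untouched, and at this temperature should spare the methyl ethers, none of which is ortho to the carbonyl; no new compound arises on the way (F0).

Further compounds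
F1 | step 3 | tert-butyl{[1-(2-{[tert-butyl(dimethyl)silyl]oxy}-3,4-dimethoxyphenyl)ethenyl]oxy}dimethylsilane | C=C(O[Si](C)(C)C(C)(C)C)c1ccc(OC)c(OC)c1O[Si](C)(C)C(C)(C)C
F2 | step 3 | (R)-3-[3-(benzyloxy)-4,5-dimethoxyphenyl]-1-(2-{[tert-butyl(dimethyl)silyl]oxy}-3,4-dimethoxyphenyl)-3-hydroxypropan-1-one | COc1cc([C@H](O)CC(=O)c2ccc(OC)c(OC)c2O[Si](C)(C)C(C)(C)C)cc(OCc2ccccc2)c1OC
F3 | step 3 | (R)-3-[3-(benzyloxy)-4,5-dimethoxyphenyl]-3-hydroxy-1-(2-hydroxy-3,4-dimethoxyphenyl)propan-1-one | COc1cc([C@H](O)CC(=O)c2ccc(OC)c(OC)c2O)cc(OCc2ccccc2)c1OC
F4 | step 2 | methyl (S)-3-[3-(benzyloxy)-4,5-dimethoxyphenyl]-3-hydroxypropanoate | COc1cc([C@@H](O)CC(=O)OC)cc(OCc2ccccc2)c1OC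
F5 | step 2 | (S)-3-[3-(benzyloxy)-4,5-dimethoxyphenyl]-3-hydroxypropanoic acid | COc1cc([C@@H](O)CC(=O)O)cc(OCc2ccccc2)c1OC
F0 | step 4 | none | none
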